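Slowness is what this flask shows at first: the over-reaction product takes until 6.00 h to reach 49.4%. But the climb feeds on the complex with two exchanged, which falls from 26.3% at 0.500 h to 0% at 6.00 h. What counts for the person taking over is therefore how much of that complex can form, not the speed of its turning.

| setting | delta | beta | flask |
|---|---|---|---|
| starting complex | 0.74 M | 1.5 M | 0.74 M |
| incoming ligand | 1.11 M | 1.11 M | 1.11 M |
| remark | the very flask that is asked about, followed so far | run made earlier |  |
| time |  |  | 20 h |

- delta (time / h: over-reaction product / %, complex with two exchanged / %): 0.500: 9.8, 26.3; 0.833: 20.9, 22.2; 1.50: 34.2, 12.9; 3.00: 46.7, 4.0; 6.00: 49.4, 0
- beta (time / h: over-reaction product / %, complex with two exchanged / %): 1.50: 4.6, 0.1; 3.00: 2.7, 0; 5.00: 4.3, 1.3; 6.00: 2.7, 0; 8.00: 6.0, 0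

(scatter of a reading: 1 percentage point)

- the earlier runs were read with a standard deviation of 1 percentage point
- reactions considered so far: complex with two exchanged -> over-reaction product; starting complex + incoming ligand -> leaving ligand + complex with one exchanged; complex with one exchanged + incoming ligand -> leaving ligand + complex with two exchanged
- the reaction counts as stopped when no species that holds the starting complex changes by six tenths of a point or more over the second half of the time

- the state of affairs at 20 h: stopped, and by what, or still going (all of the starting complex has reacted / it is still moving)
- amount of over-reaction product at 20 h, in percent of the starting complex charged

Each exchange takes one incoming ligand. The quantity to carry is the second-exchange share: incoming ligand charged minus starting complex charged, divided by starting complex charged, 50.0% in this flask. When a flask holds neither incoming ligand nor complex with two exchanged, counting ligands gives over-reaction product = share + starting complex left, so the survivor is a correction to be reckoned separately. In this flask the readings at 3.00 h and 6.00 h suggest that it is small, so my reckoning expects about 50.0% of over-reaction product at 20 h, the rest as complex with one exchanged. Do not top up with incoming ligand, as that raises the share.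

The forecast says all of the starting complex has reacted, with 50% of over-reaction product: “The ligand is the limiting factor”.

The simulation of this flask gives all of the starting complex has reacted, with 50.0%.

    complex with two exchanged → over-reaction product (k = 0.0197 min⁻¹)
    starting complex + incoming ligand → leaving ligand + complex with one exchanged (k = 0.836 M⁻¹ min⁻¹)
    complex with one exchanged + incoming ligand → leaving ligand + complex with two exchanged (k = 0.0678 M⁻¹ min⁻¹)

In this flask the share plus the starting complex left, 0.0068%, gives 50.0%, so the correction does not reach the printed figure. The falling level of incoming ligand, the limiting reagent, holds this flask at that value: it ends at 0%, and the run with its level held gives 100%. In the neighbour charged with 0.44 M of incoming ligand, the share is −40.5%, and the starting complex left there, 43%, lifts it to about 2.20%; the computed value is 2.20%.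

(The earlier runs and the new flask stem from a simulated flask for an exercise; the scatter is artificial.)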